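**Strategy.** Everything rests on cutting the O1–C5 bond of the γ-lactone ring (O1, C2, C3, C4, C5). Without O1 and the two C3 substituents, C2–C5 form an achiral 3-(3,4-dimethoxybenzyl)cyclobutanone in which the future C3 and C5 are enantiotopic CH2 groups beside the C2 carbonyl. A catalytic asymmetric Baeyer–Villiger oxidation lets one of them migrate from C2 to oxygen: this single shift makes the O1–C5 bond, expands the four-membered ring to the lactone and turns C4 into an R stereocentre. The cyclobutanone comes from methyl eugenol and dichloroketene; C3 benzylation, enolate hydroxylation and hydrogenolysis complete trachelogenin.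

Key step: step 3

Remark: the route assumes that the ligand enantiomer used in step 3 is the one that delivers the (R)-lactone; if the other sense of induction is found, the antipodal ligand is used.

Step 1
Reactants: 1 4-allyl-1,2-dimethoxybenzene (methyl eugenol)
Product: 2 2,2-dichloro-3-(3,4-dimethoxybenzyl)cyclobutan-1-one (racemic)
Conditions: Cl3CCOCl, Zn–Cu couple, POCl3, Et2O, reflux
Reagents that add atoms: trichloroacetyl chloride, ClC(=O)C(Cl)(Cl)Cl
Why: Dichloroketene, formed by zinc dechlorination of the acid chloride, should undergo a thermal [2+2] ketene–alkene cycloaddition in which the terminal CH2 of the alkene bonds to the ketene carbonyl carbon, giving the 2,2-dichloro-3-substituted cyclobutanone as a racemate whose stereocentre is erased in step 2.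

Step 2
Reactants: 2 2,2-dichloro-3-(3,4-dimethoxybenzyl)cyclobutan-1-one
Product: 3 3-(3,4-dimethoxybenzyl)cyclobutan-1-one
Conditions: Zn dust, AcOH, 25 to 60 °C
Reagents that add atoms: none
Why: Reductive dehalogenation of the α,α-dichloro ketone by zinc in acetic acid should remove both chlorines and leave the achiral, mirror-symmetric 3-substituted cyclobutanone.

Step 3
Reactants: 3 3-(3,4-dimethoxybenzyl)cyclobutan-1-one
Product: 5 (R)-4-(3,4-dimethoxybenzyl)dihydrofuran-2(3H)-one, via Criegee adduct 4 (not isolated)
Conditions: Sc(OTf)3 (5 mol%), C2-symmetric amino-acid-derived chiral N,N'-dioxide bis(anilide) ligand (5 mol%), mCPBA (1.2 equiv), EtOAc, −20 °C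
Reagents that add atoms: mCPBA (3-chloroperoxybenzoic acid), OOC(=O)c1cccc(Cl)c1
Why: Baeyer–Villiger oxidation: mCPBA adds to the scandium-bound carbonyl to give Criegee adduct 4, and one of the two enantiotopic ring CH2 groups migrates from carbon to the proximal peroxide oxygen with loss of 3-chlorobenzoate, which forms the O–CH2 bond. The closest known reaction type is the catalytic asymmetric Baeyer–Villiger desymmetrisation of 3-substituted cyclobutanones. The five-membered lactone is closed by ring expansion of the four-membered ring through this 1,2-shift, driven by release of cyclobutanone strain. The stereocentre (C4 of the lactone) has no bond made or broken but becomes stereogenic when the chiral scandium–ligand complex decides which CH2 group lies antiperiplanar to the O–O bond, and the ligand enantiomer is chosen to give R. The step needs selection between enantiotopic groups and chemoselectivity for the ketone over the dimethoxyarene: regioselectivity is no issue because both migrating carbons are equivalent CH2 groups, the pseudo-equatorial benzyl group on the puckered ring gives the catalyst a handle to tell them apart, and the strained ketone reacts at −20 °C where arene oxidation is slow.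

Step 4
Reactants: 6 [4-(benzyloxy)-3-methoxyphenyl]methanol
Product: 7 1-(benzyloxy)-4-(bromomethyl)-2-methoxybenzene
Conditions: PBr3 (0.4 equiv), Et2O, 0 °C; used at once
Reagents that add atoms: phosphorus tribromide, BrP(Br)Br
Why: Alcohol-to-bromide substitution with PBr3: the benzylic alcohol is activated as a phosphite ester and displaced by bromide (SN2), while the aryl benzyl ether is untouched.

Step 5
Reactants: 5 (R)-4-(3,4-dimethoxybenzyl)dihydrofuran-2(3H)-one; 7 1-(benzyloxy)-4-(bromomethyl)-2-methoxybenzene
Product: 9 (3R,4R)-3-[4-(benzyloxy)-3-methoxybenzyl]-4-(3,4-dimethoxybenzyl)dihydrofuran-2(3H)-one (O-benzylarctigenin), via lithium enolate 8 (not isolated)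
Conditions: LiN(SiMe3)2 (1.05 equiv), THF, −78 °C; then 7, DMPU, −78 to −30 °C
Reagents that add atoms: none
Why: Lactone enolate alkylation: the bromide should enter anti to the C4 substituent and give the trans (3R,4R) lactone, although the C3 configuration is of no consequence because step 6 makes C3 planar again.

Step 6
Reactants: 9 (3R,4R)-3-[4-(benzyloxy)-3-methoxybenzyl]-4-(3,4-dimethoxybenzyl)dihydrofuran-2(3H)-one
Product: 11 (3S,4S)-3-[4-(benzyloxy)-3-methoxybenzyl]-4-(3,4-dimethoxybenzyl)-3-hydroxydihydrofuran-2(3H)-one (O-benzyltrachelogenin), via potassium enolate 10 (not isolated)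
Conditions: KN(SiMe3)2 (1.3 equiv), THF, −78 °C; then racemic 3-phenyl-2-(phenylsulfonyl)oxaziridine, −78 °C; AcOH quench
Reagents that add atoms: 3-phenyl-2-(phenylsulfonyl)oxaziridine, O=S(=O)(c1ccccc1)N1OC1c1ccccc1
Why: Davis enolate oxidation: the oxaziridine transfers oxygen to C3 of the potassium enolate, and by the established behaviour of trans-2,3-dibenzylbutyrolactone enolates (A(1,2) strain turns the arene of the C3 benzyl group onto the face anti to the C4 substituent and shields it) oxygen should enter cis to the C4 benzyl group, giving the (3S,4S) tertiary alcohol with the benzyl groups trans; C4 is unchanged in space and its descriptor becomes S only because C3 now outranks C5.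

Step 7
Reactants: 11 (3S,4S)-3-[4-(benzyloxy)-3-methoxybenzyl]-4-(3,4-dimethoxybenzyl)-3-hydroxydihydrofuran-2(3H)-one
Product: 12 trachelogenin, (3S,4S)-4-(3,4-dimethoxybenzyl)-3-hydroxy-3-(4-hydroxy-3-methoxybenzyl)dihydrofuran-2(3H)-one
Conditions: H2 (1 atm), 10% Pd/C, EtOAc/EtOH, 25 °C
Reagents that add atoms: none
Why: Catalytic hydrogenolysis should cleave the aryl benzyl ether while the lactone, the non-benzylic tertiary alcohol and both stereocentres stay untouched.

**Compound list**

1 | 4-allyl-1,2-dimethoxybenzene (methyl eugenol) | C=CCc1ccc(OC)c(OC)c1 | starting material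
2 | 2,2-dichloro-3-(3,4-dimethoxybenzyl)cyclobutan-1-one (racemic) | O=C1CC(Cc2ccc(OC)c(OC)c2)C1(Cl)Cl | intermediate
3 | 3-(3,4-dimethoxybenzyl)cyclobutan-1-one (achiral) | O=C1CC(Cc2ccc(OC)c(OC)c2)C1 | intermediate
4 | Criegee adduct, 3-(3,4-dimethoxybenzyl)-1-hydroxycyclobutyl 3-chloroperoxybenzoate (not isolated) | OC1(OOC(=O)c2cccc(Cl)c2)CC(Cc2ccc(OC)c(OC)c2)C1 | intermediate
5 | (R)-4-(3,4-dimethoxybenzyl)dihydrofuran-2(3H)-one | O=C1OC[C@@H](C1)Cc1ccc(OC)c(OC)c1 | intermediate
6 | [4-(benzyloxy)-3-methoxyphenyl]methanol | COc1cc(CO)ccc1OCc1ccccc1 | starting material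
7 | 1-(benzyloxy)-4-(bromomethyl)-2-methoxybenzene | COc1cc(CBr)ccc1OCc1ccccc1 | intermediate
8 | lithium enolate of 5, lithium (R)-4-(3,4-dimethoxybenzyl)-4,5-dihydrofuran-2-olate (not isolated) | [Li+].[O-]C1=C[C@@H](Cc2ccc(OC)c(OC)c2)CO1 | intermediate
9 | (3R,4R)-3-[4-(benzyloxy)-3-methoxybenzyl]-4-(3,4-dimethoxybenzyl)dihydrofuran-2(3H)-one (O-benzylarctigenin) | COc1cc(C[C@H]2C(=O)OC[C@@H]2Cc2ccc(OC)c(OC)c2)ccc1OCc1ccccc1 | intermediate
10 | potassium enolate of 9, potassium (R)-3-[4-(benzyloxy)-3-methoxybenzyl]-4-(3,4-dimethoxybenzyl)-4,5-dihydrofuran-2-olate (not isolated) | [K+].[O-]C1=C(Cc2ccc(OCc3ccccc3)c(OC)c2)[C@@H](Cc2ccc(OC)c(OC)c2)CO1 | intermediate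
11 | (3S,4S)-3-[4-(benzyloxy)-3-methoxybenzyl]-4-(3,4-dimethoxybenzyl)-3-hydroxydihydrofuran-2(3H)-one (O-benzyltrachelogenin) | COc1cc(C[C@@]2(O)C(=O)OC[C@@H]2Cc2ccc(OC)c(OC)c2)ccc1OCc1ccccc1 | intermediate
12 | trachelogenin, (3S,4S)-4-(3,4-dimethoxybenzyl)-3-hydroxy-3-(4-hydroxy-3-methoxybenzyl)dihydrofuran-2(3H)-one | COc1cc(C[C@@]2(O)C(=O)OC[C@@H]2Cc2ccc(OC)c(OC)c2)ccc1O | target

**Step count.** Total: 7 steps. Longest linear sequence: 6 steps (steps 1, 2, 3, 5, 6, 7); step 4 is a one-step side branch.

**Steps most likely to fail**

1. Step 3. The catalyst may discriminate poorly between the two enantiotopic CH2 groups of the Criegee adduct, because the substituent is a flexible benzyl group and not an aryl group directly on the ring; the lactone would then form with low enantiomeric purity. Fallback, setting out from 3 and returning at 5: the enantiotopic α-methylene groups are told apart by deprotonation instead of migration. Treatment of 3 with lithium bis[(S)-1-phenylethyl]amide or its (R,R) antipode, whichever gives the R product, in the presence of Me3SiCl (THF, −100 °C) should give the silyl enol ether (R)-3-(3,4-dimethoxybenzyl)-1-(trimethylsilyloxy)cyclobut-1-ene F1. Ozonolysis with a controlled amount of O3 (CH2Cl2/MeOH, −78 °C) and reduction of the ozonide with NaBH4 should give (R)-3-(3,4-dimethoxybenzyl)-4-hydroxybutanoic acid F2, which lactonises on acidification to 5. This variant closes the ring at the acyl carbon–oxygen bond.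

2. Step 6. Oxygen transfer may show poor facial selectivity at the tetrasubstituted enolate, and the enolate may add to the sulfonimine formed from the oxidant. Fallback, setting out from 5 and returning at 11: the order of the two C3 bond formations is reversed, so that the carbon electrophile enters anti to the C4 group. Lithium enolate 8 is oxidised with the same oxaziridine to (3R,4S)-4-(3,4-dimethoxybenzyl)-3-hydroxydihydrofuran-2(3H)-one F3. Its alkoxide–enolate dianion (LiN(iPr)2, 2.2 equiv, THF/DMPU, −78 °C) is then C-benzylated with 7 anti to the C4 benzyl group, which places the two benzyl groups trans and the hydroxyl cis to the C4 benzyl group, as in 11.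

3. Step 5. The electron-rich bromide 7 may ionise and self-condense, and proton exchange between product and enolate may lead to dialkylation. Fallback, setting out from 5 and returning at 9: aldol addition of enolate 8 to 4-(benzyloxy)-3-methoxybenzaldehyde (THF, −78 °C) should give (3S,4R)-3-{[4-(benzyloxy)-3-methoxyphenyl](hydroxy)methyl}-4-(3,4-dimethoxybenzyl)dihydrofuran-2(3H)-one F4 as a mixture of carbinol epimers. Ionic hydrogenation of the electron-rich benzylic alcohol (Et3SiH, CF3CO2H, CH2Cl2, 0 °C) then removes the hydroxyl and gives 9.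

**Further compounds**

F1 | step 3 | (R)-3-(3,4-dimethoxybenzyl)-1-(trimethylsilyloxy)cyclobut-1-ene | C[Si](C)(C)OC1=C[C@@H](C1)Cc1ccc(OC)c(OC)c1
F2 | step 3 | (R)-3-(3,4-dimethoxybenzyl)-4-hydroxybutanoic acid | OC[C@@H](CC(=O)O)Cc1ccc(OC)c(OC)c1
F3 | step 6 | (3R,4S)-4-(3,4-dimethoxybenzyl)-3-hydroxydihydrofuran-2(3H)-one | O[C@H]1C(=O)OC[C@@H]1Cc1ccc(OC)c(OC)c1
F4 | step 5 | (3S,4R)-3-{[4-(benzyloxy)-3-methoxyphenyl](hydroxy)methyl}-4-(3,4-dimethoxybenzyl)dihydrofuran-2(3H)-one (carbinol epimers) | COc1cc(C(O)[C@H]2C(=O)OC[C@@H]2Cc2ccc(OC)c(OC)c2)ccc1OCc1ccccc1
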